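**Retrosynthetic overview**

- Locants: ring C1 (CH–OAc), C2, C3(Me)=C4, C5, C6=C7(C10HO), C8(C11HO), C9 (side chain). Target ⇐ double Swern oxidation, silyl ether cleavage, acetylation ⇐ diol ⇐ bridged γ-lactone in which the C1 oxygen is tied to C11(=O).
- Key disconnection: ring expansion of a cyclohexene (C11, C4, C5, C6=C7, C8) to the nine-membered ring. C1–C2 is formed and C11–C4 is broken in one 2-oxonia-Cope shift of an oxocarbenium ion made in the flask from an aldehyde (C1) and a dimethyl ketal (C11).
- Enabling feature: the C1 oxygen is 1,3 to C11 (over C9–C8) and homoallylic to C3=C4. With O bonded to C11 (five-membered ring O–C1–C9–C8–C11) and C11 still bonded to C4, the atoms C1=O+, O, C11, C4, C3, C2 form a chair six-membered array, and ester formation at C11 drives the shift.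
- Aldehyde ketal ⇐ Ireland–Claisen rearrangement (C8–C9 bond, both centres) of the (S)-citronellate of a cis-4,4-dimethoxy-5-isopropenylcyclohex-2-enol ⇐ Luche reduction ⇐ asymmetric rhodium-catalysed isopropenyl addition to a p-quinone monoketal ⇐ 2-hydroxy-5-methoxybenzaldehyde.
- Order of rings: six-membered carbocycle (from the arene); oxolanylium ring (transient); nine-membered ring (by the ring expansion, which leaves a lactone bridge that is later cleaved by reduction).

Key step: step 10

**Route**

Step 1
Reactants: 1 2-hydroxy-5-methoxybenzaldehyde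
Product: 2 2-(hydroxymethyl)-4-methoxyphenol
Conditions: NaBH4, MeOH, 0 °C
Reagents that add atoms: none
Why: Borohydride reduction of the aryl aldehyde to the benzylic alcohol, with no other reducible group and no stereocentre.

Step 2
Reactants: 2 2-(hydroxymethyl)-4-methoxyphenol
Product: 3 2-{[(tert-butyldimethylsilyl)oxy]methyl}-4-methoxyphenol
Conditions: TBSCl (1.05 equiv), imidazole, CH2Cl2, 0 °C; then K2CO3, MeOH (brief)
Reagents that add atoms: tert-butyldimethylsilyl chloride, CC(C)(C)[Si](C)(C)Cl
Why: Imidazole-mediated silylation at 0 °C should take the unhindered primary benzylic hydroxyl in preference to the hydrogen-bonded phenol, and any aryl silyl ether is cleaved again by the carbonate treatment (chemoselective silyl ether formation).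

Step 3
Reactants: 3 2-{[(tert-butyldimethylsilyl)oxy]methyl}-4-methoxyphenol
Product: 4 2-{[(tert-butyldimethylsilyl)oxy]methyl}-4,4-dimethoxycyclohexa-2,5-dien-1-one
Conditions: PhI(OAc)2, MeOH, 0 °C
Reagents that add atoms: methanol, CO
Why: Oxidative dearomatisation of a 4-methoxyphenol by the hypervalent iodine reagent in methanol traps the phenoxonium ion at the para position as the p-quinone monoketal, which introduces the future aldehyde carbon C11 at the ketal oxidation level.

Step 4
Reactants: 4 2-{[(tert-butyldimethylsilyl)oxy]methyl}-4,4-dimethoxycyclohexa-2,5-dien-1-one; 5 4,4,5,5-tetramethyl-2-(prop-1-en-2-yl)-1,3,2-dioxaborolane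
Product: 6 (5R)-2-{[(tert-butyldimethylsilyl)oxy]methyl}-4,4-dimethoxy-5-(prop-1-en-2-yl)cyclohex-2-en-1-one
Conditions: [Rh(OH)((R)-BINAP)]2 (3 mol %), KOH (cat.), dioxane/H2O 10:1, 40 °C
Reagents that add atoms: none
Why: Rhodium-catalysed asymmetric 1,4-addition of an alkenylboron reagent (Hayashi–Miyaura type) should go to the unsubstituted enone arm only, since the other arm is alpha-substituted, and the (R)-BINAP complex is expected, by analogy with the face selection known for cyclohex-2-enone, to set the (5R) centre that later steers C8.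

Step 5
Reactants: 6 (5R)-2-{[(tert-butyldimethylsilyl)oxy]methyl}-4,4-dimethoxy-5-(prop-1-en-2-yl)cyclohex-2-en-1-one
Product: 7 (1R,5R)-2-{[(tert-butyldimethylsilyl)oxy]methyl}-4,4-dimethoxy-5-(prop-1-en-2-yl)cyclohex-2-en-1-ol (hydroxyl cis to isopropenyl)
Conditions: NaBH4, CeCl3·7H2O, MeOH, −78 °C
Reagents that add atoms: none
Why: Luche reduction gives 1,2-reduction by axial hydride attack, which places the hydroxyl cis (pseudo-diequatorial) to the isopropenyl group as in the reduction of other 5-substituted cyclohexenones.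

Step 6
Reactants: 7 (1R,5R)-2-{[(tert-butyldimethylsilyl)oxy]methyl}-4,4-dimethoxy-5-(prop-1-en-2-yl)cyclohex-2-en-1-ol; 8 (S)-citronellic acid [(3S)-3,7-dimethyloct-6-enoic acid]
Product: 9 (1R,5R)-2-{[(tert-butyldimethylsilyl)oxy]methyl}-4,4-dimethoxy-5-(prop-1-en-2-yl)cyclohex-2-en-1-yl (3S)-3,7-dimethyloct-6-enoate
Conditions: DCC, DMAP (cat.), CH2Cl2, 0 °C → rt
Reagents that add atoms: none
Why: Steglich esterification (carbodiimide, DMAP) joins the two fragments without touching any stereocentre.

Step 7
Reactants: 9 (1R,5R)-2-{[(tert-butyldimethylsilyl)oxy]methyl}-4,4-dimethoxy-5-(prop-1-en-2-yl)cyclohex-2-en-1-yl (3S)-3,7-dimethyloct-6-enoate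
Product: 12 (2R,3S)-2-[(1R,5R)-2-{[(tert-butyldimethylsilyl)oxy]methyl}-6,6-dimethoxy-5-(prop-1-en-2-yl)cyclohex-2-en-1-yl]-3,7-dimethyloct-6-enoic acid, via silyl ketene acetal 10 (not isolated), via trimethylsilyl ester 11 (not isolated)
Conditions: LiN(i-Pr)2, THF/DMPU 4:1, −78 °C; TMSCl, Et3N; −78 → 45 °C; then K2CO3, MeOH/H2O, work-up at pH 5
Reagents that add atoms: none
Why: Ireland–Claisen rearrangement: enolisation in the presence of DMPU gives the (Z)-silyl ketene acetal, the [3,3] shift is suprafacial on the face of the C–O bond so that C8 is formed cis to the isopropenyl group, and C9 is set by the boat transition state that is the only one open here (the chair would put the ketene acetal over the axial isopropenyl group), with the citronellyl chain pointing away from the ketal.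

Step 8
Reactants: 12 (2R,3S)-2-[(1R,5R)-2-{[(tert-butyldimethylsilyl)oxy]methyl}-6,6-dimethoxy-5-(prop-1-en-2-yl)cyclohex-2-en-1-yl]-3,7-dimethyloct-6-enoic acid
Product: 13 (2R,3S)-2-[(1R,5R)-2-{[(tert-butyldimethylsilyl)oxy]methyl}-6,6-dimethoxy-5-(prop-1-en-2-yl)cyclohex-2-en-1-yl]-3,7-dimethyloct-6-en-1-ol
Conditions: LiAlH4, THF, 0 °C → rt
Reagents that add atoms: none
Why: Hydride reduction of the carboxylic acid to the primary alcohol; silyl ether, ketal and alkenes are inert to LiAlH4.

Step 9
Reactants: 13 (2R,3S)-2-[(1R,5R)-2-{[(tert-butyldimethylsilyl)oxy]methyl}-6,6-dimethoxy-5-(prop-1-en-2-yl)cyclohex-2-en-1-yl]-3,7-dimethyloct-6-en-1-ol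
Product: 14 (2R,3S)-2-[(1R,5R)-2-{[(tert-butyldimethylsilyl)oxy]methyl}-6,6-dimethoxy-5-(prop-1-en-2-yl)cyclohex-2-en-1-yl]-3,7-dimethyloct-6-enal
Conditions: Dess–Martin periodinane, NaHCO3, CH2Cl2, 0 °C
Reagents that add atoms: none
Why: Buffered Dess–Martin oxidation gives the alpha-branched aldehyde under neutral conditions, so that neither the C9 centre nor the ketal is disturbed.

Step 10
Reactants: 14 (2R,3S)-2-[(1R,5R)-2-{[(tert-butyldimethylsilyl)oxy]methyl}-6,6-dimethoxy-5-(prop-1-en-2-yl)cyclohex-2-en-1-yl]-3,7-dimethyloct-6-enal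
Product: 17 bridged γ-lactone (9-oxabicyclo[6.2.1]undeca-2,5-dien-10-one core: nine-membered ring of the target with the C1 oxygen joined to C8 through C11=O; C7 carries CH2OTBS; C3=C4 E; C6=C7 cis in the ring), via oxolanylium triflate 15 (not isolated), via methyl lactonium triflate 16 (not isolated)
Conditions: TMSOTf (0.2 equiv), CH2Cl2 (0.01 M), −78 → −30 °C; then Et3N, aq. NaHCO3
Reagents that add atoms: none
Why: Proposed new method: TMSOTf ionises the dimethyl ketal, the aldehyde oxygen adds to the methoxycarbenium ion (5-exo-trig) and gives the cis-fused oxolanylium ion 15, whose atoms C1=O+, O, C11, C4, C3 and C2 form a 2-oxonia-1,5-diene; a [3,3] shift (2-oxonia-Cope rearrangement, or Prins addition followed by Grob fragmentation if stepwise) makes C1–C2, breaks C11–C4 and leaves the O-methyl lactonium ion 16, which passes its methyl group to TMSOMe (Me2O) and so regenerates TMSOTf. The closest known reactions are the Lewis-acid-catalysed allyl transfer from homoallylic alcohols to aldehydes through hemiacetal-derived oxocarbenium ions and the reversible 2-oxonia-Cope shifts that accompany Prins cyclisations; not yet shown is a ketal carbon as the allyl donor, which ends as an ester and thereby makes the shift irreversible and pays for the strain of the (E)-cyclononene. Two rings close: the oxolane by 5-exo addition of oxygen to carbon, and the nine-membered carbocycle not end to end but by enlargement of the cyclohexene by three atoms through a six-membered chair transition state shaped like an 8-oxabicyclo[3.2.1]octane (C1 and C11 bridgeheads, O the one-atom bridge, C9–C8 the two-atom bridge). C1 is set by the tether, because the allyl terminus C2 can only reach C1 on the face of the oxolane ring that carries C4 and C7, i.e. cis to the C8–C7 bond and to the C9 side chain; the C3=C4 geometry is (E) because C5, tied back to C8 by the six-membered ring, must sit equatorial (anti to C2) in the chair; C6=C7 stays cis as it was in the cyclohexene; C8, C9 and the side-chain centre are not touched. The step needs the shift through the isopropenyl arm to beat the boat-like shift through the ring double bond, proton loss to enol ethers and Prins capture of C1 by the side-chain alkene; the all-cis placement of isopropenyl group, ring oxygen and C9 chain on the cyclohexene (steps 4, 5 and 7), which holds C2 next to C1 in a rigid frame, the base-free low-temperature conditions and the exothermic conversion of ketal plus aldehyde into a lactone are what should secure this.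

Step 11
Reactants: 17 bridged γ-lactone
Product: 18 diol (nine-membered ring with C1–OH; C8–CH2OH; C7–CH2OTBS)
Conditions: LiAlH4, THF, 0 °C
Reagents that add atoms: none
Why: LiAlH4 reduces the strained lactone to the 1,4-diol, which frees the C1 hydroxyl and brings C11 to the alcohol level for the final oxidation.

Step 12
Reactants: 18 diol (C1–OH; C8–CH2OH; C7–CH2OTBS)
Product: 19 bis-silyl ether (C1–OH; C8–CH2OTBS; C7–CH2OTBS)
Conditions: TBSCl (1.1 equiv), imidazole, CH2Cl2, 0 °C
Reagents that add atoms: tert-butyldimethylsilyl chloride, CC(C)(C)[Si](C)(C)Cl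
Why: Chemoselective silylation of the primary hydroxyl in the presence of the hindered secondary C1 hydroxyl.

Step 13
Reactants: 19 bis-silyl ether (C1–OH)
Product: 20 C1 acetate of the bis-silyl ether
Conditions: Ac2O, DMAP, pyridine, rt
Reagents that add atoms: acetic anhydride, CC(=O)OC(C)=O
Why: DMAP-catalysed acetylation of the only free hydroxyl.

Step 14
Reactants: 20 C1 acetate of the bis-silyl ether
Product: 21 acetoxy diol (C1–OAc; C7–CH2OH; C8–CH2OH)
Conditions: HF·pyridine, pyridine, THF, 0 °C
Reagents that add atoms: none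
Why: Buffered fluoride cleavage of both primary silyl ethers leaves the acetate in place (no basic conditions, so no acyl migration).

Step 15
Reactants: 21 acetoxy diol (C1–OAc; C7–CH2OH; C8–CH2OH)
Product: 22 target, (1R,2E,5E,8R,9R)-8-(acetyloxy)-6-methyl-9-[(2S)-6-methylhept-5-en-2-yl]cyclonona-2,5-diene-1,2-dicarbaldehyde
Conditions: (COCl)2, DMSO, CH2Cl2, −78 °C; Et3N, −78 → −20 °C
Reagents that add atoms: none
Why: Swern oxidation converts both primary hydroxyls into alkoxysulfonium ions before the base is added, so that no lactol can form between them, and the low temperature should keep the C8 centre next to the new aldehyde intact, as in the oxidation of related 2-ene-1,4-diols to ene-dials.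

**Compound list**

1 | 2-hydroxy-5-methoxybenzaldehyde | COc1ccc(O)c(C=O)c1 | starting material
2 | 2-(hydroxymethyl)-4-methoxyphenol | COc1ccc(O)c(CO)c1 | intermediate
3 | 2-{[(tert-butyldimethylsilyl)oxy]methyl}-4-methoxyphenol | COc1ccc(O)c(CO[Si](C)(C)C(C)(C)C)c1 | intermediate
4 | 2-{[(tert-butyldimethylsilyl)oxy]methyl}-4,4-dimethoxycyclohexa-2,5-dien-1-one | COC1(OC)C=CC(=O)C(CO[Si](C)(C)C(C)(C)C)=C1 | intermediate
5 | 4,4,5,5-tetramethyl-2-(prop-1-en-2-yl)-1,3,2-dioxaborolane | CC(=C)B1OC(C)(C)C(C)(C)O1 | starting material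
6 | (5R)-2-{[(tert-butyldimethylsilyl)oxy]methyl}-4,4-dimethoxy-5-(prop-1-en-2-yl)cyclohex-2-en-1-one | O=C1C[C@H](C(C)=C)C(OC)(OC)C=C1CO[Si](C)(C)C(C)(C)C | intermediate
7 | (1R,5R)-2-{[(tert-butyldimethylsilyl)oxy]methyl}-4,4-dimethoxy-5-(prop-1-en-2-yl)cyclohex-2-en-1-ol | O[C@@H]1C[C@H](C(C)=C)C(OC)(OC)C=C1CO[Si](C)(C)C(C)(C)C | intermediate
8 | (S)-citronellic acid | OC(=O)C[C@@H](C)CCC=C(C)C | starting material
9 | (1R,5R)-2-{[(tert-butyldimethylsilyl)oxy]methyl}-4,4-dimethoxy-5-(prop-1-en-2-yl)cyclohex-2-en-1-yl (3S)-3,7-dimethyloct-6-enoate | O=C(C[C@@H](C)CCC=C(C)C)O[C@@H]1C[C@H](C(C)=C)C(OC)(OC)C=C1CO[Si](C)(C)C(C)(C)C | intermediate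
10 | (Z)-O-trimethylsilyl ketene acetal of ester 9 | C[Si](C)(C)O/C(O[C@@H]1C[C@H](C(C)=C)C(OC)(OC)C=C1CO[Si](C)(C)C(C)(C)C)=C\[C@@H](C)CCC=C(C)C | intermediate
11 | trimethylsilyl ester of acid 12 | C[Si](C)(C)OC(=O)[C@H]([C@@H](C)CCC=C(C)C)[C@@H]1C(CO[Si](C)(C)C(C)(C)C)=CC[C@H](C(C)=C)C1(OC)OC | intermediate
12 | (2R,3S)-2-[(1R,5R)-2-{[(tert-butyldimethylsilyl)oxy]methyl}-6,6-dimethoxy-5-(prop-1-en-2-yl)cyclohex-2-en-1-yl]-3,7-dimethyloct-6-enoic acid | OC(=O)[C@H]([C@@H](C)CCC=C(C)C)[C@@H]1C(CO[Si](C)(C)C(C)(C)C)=CC[C@H](C(C)=C)C1(OC)OC | intermediate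
13 | (2R,3S)-2-[(1R,5R)-2-{[(tert-butyldimethylsilyl)oxy]methyl}-6,6-dimethoxy-5-(prop-1-en-2-yl)cyclohex-2-en-1-yl]-3,7-dimethyloct-6-en-1-ol | OC[C@H]([C@@H](C)CCC=C(C)C)[C@@H]1C(CO[Si](C)(C)C(C)(C)C)=CC[C@H](C(C)=C)C1(OC)OC | intermediate
14 | (2R,3S)-2-[(1R,5R)-2-{[(tert-butyldimethylsilyl)oxy]methyl}-6,6-dimethoxy-5-(prop-1-en-2-yl)cyclohex-2-en-1-yl]-3,7-dimethyloct-6-enal | O=C[C@H]([C@@H](C)CCC=C(C)C)[C@@H]1C(CO[Si](C)(C)C(C)(C)C)=CC[C@H](C(C)=C)C1(OC)OC | intermediate
15 | cis-fused oxolanylium triflate (C1=O+ bonded to methoxy-bearing C11; five-membered ring O–C1–C9–C8–C11 fused to the cyclohexene) | CO[C@@]12[O+]=C[C@H]([C@@H](C)CCC=C(C)C)[C@@H]1C(CO[Si](C)(C)C(C)(C)C)=CC[C@@H]2C(C)=C.[O-]S(=O)(=O)C(F)(F)F | intermediate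
16 | O-methyl lactonium triflate of lactone 17 | C[O+]=C1O[C@@H]2C/C(C)=C/C/C=C(/CO[Si](C)(C)C(C)(C)C)[C@H]1[C@H]2[C@@H](C)CCC=C(C)C.[O-]S(=O)(=O)C(F)(F)F | intermediate
17 | bridged γ-lactone (C1–O–C11(=O)–C8 bridge over the nine-membered diene ring; C7–CH2OTBS) | O=C1O[C@@H]2C/C(C)=C/C/C=C(/CO[Si](C)(C)C(C)(C)C)[C@H]1[C@H]2[C@@H](C)CCC=C(C)C | intermediate
18 | diol (C1–OH; C8–CH2OH; C7–CH2OTBS) | O[C@@H]1C/C(C)=C/C/C=C(/CO[Si](C)(C)C(C)(C)C)[C@H](CO)[C@H]1[C@@H](C)CCC=C(C)C | intermediate
19 | bis-silyl ether (C1–OH; C8–CH2OTBS; C7–CH2OTBS) | O[C@@H]1C/C(C)=C/C/C=C(/CO[Si](C)(C)C(C)(C)C)[C@H](CO[Si](C)(C)C(C)(C)C)[C@H]1[C@@H](C)CCC=C(C)C | intermediate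
20 | C1 acetate of 19 | CC(=O)O[C@@H]1C/C(C)=C/C/C=C(/CO[Si](C)(C)C(C)(C)C)[C@H](CO[Si](C)(C)C(C)(C)C)[C@H]1[C@@H](C)CCC=C(C)C | intermediate
21 | acetoxy diol (C1–OAc; C7–CH2OH; C8–CH2OH) | CC(=O)O[C@@H]1C/C(C)=C/C/C=C(/CO)[C@H](CO)[C@H]1[C@@H](C)CCC=C(C)C | intermediate
22 | (1R,2E,5E,8R,9R)-8-(acetyloxy)-6-methyl-9-[(2S)-6-methylhept-5-en-2-yl]cyclonona-2,5-diene-1,2-dicarbaldehyde | CC(=O)O[C@@H]1C/C(C)=C/C/C=C(/C=O)[C@H](C=O)[C@H]1[C@@H](C)CCC=C(C)C | target

**Step count and risks**

Total step count: 15. Longest linear sequence: 15 steps (1 → 22); 5 and 8 are bought.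

Steps most likely to fail:

1. Step 10 (the proposed new method). What may go wrong: the oxocarbenium ions are drained before the [3,3] shift. The two likely drains are capture of the C1 cation by the trisubstituted double bond of the side chain (a Prins closure of the kind known for citronellal) and loss of a proton from the ketal-derived cation to an enol ether, which would also erode C8. The fallback splits the event into two operations of known type; it sets out from 14 and comes back at 17. The ketal of 14 is hydrolysed (PPTS, acetone/H2O, 0 °C) to the keto aldehyde F1. TiCl4 in CH2Cl2 at −78 °C then closes the aldehyde onto the isopropenyl group with capture of chloride (halo-Prins closure), which makes the C1–C2 bond and gives the seven-membered tertiary chloride F2 with the C1 oxygen next to the ketone. KOt-Bu in THF at −40 °C adds the C1 alkoxide to the ketone, and the hemiketal alkoxide undergoes Grob fragmentation (chloride leaves, the C11–C4 bond breaks, C3=C4 forms) to lactone 17. The fragmentation cannot revert because chloride is lost. This fallback answers the proton-loss pathway; it does not remove the side-chain competition, since the aldehyde is still activated by a Lewis acid.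

2. Step 7. What may go wrong: the rearrangement is slow, because the reacting conformer holds the C–O bond and the isopropenyl group 1,3-diaxial and the new bond is formed next to the quaternary ketal carbon. Decomposition of the enolate (elimination to a ketene) and leakage of ketene acetal geometry would then lower conversion and the selectivity at C9. The fallback is an aliphatic Claisen rearrangement of a preformed enol ether; it sets out from 7 and comes back at 14, so that steps 6 to 9 are not needed. Commercial (S)-citronellal is converted in one pot (nonafluorobutanesulfonyl fluoride, phosphazene base) into the alkyne F3. Hydrozirconation with Cp2Zr(H)Cl and iodination give the vinyl iodide F4. Copper-catalysed C–O coupling with 7 (CuI, 3,4,7,8-tetramethyl-1,10-phenanthroline, Cs2CO3, toluene, 80 °C) gives the allyl vinyl ether F5, whose (E) geometry places the chain as in ketene acetal 10. Heating to 120 °C gives aldehyde 14 through the same boat transition state, without a base and without an enolisation step.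

3. Step 4. What may go wrong: insufficient face discrimination at rhodium, because the reacting β-carbon lies next to the quaternary ketal carbon, or an induction sense opposite to the one assumed by analogy. The fallback replaces asymmetric catalysis by a resolution; it sets out from 4 and comes back at 9. Copper-catalysed addition of isopropenylmagnesium bromide (CuI cat., THF, −40 °C) gives the racemic enone F6. Luche reduction gives the racemic cis-alcohol F7. Esterification with 8 as in step 6 gives 9 together with the diastereomeric ester F8, and the two are separated by chromatography; no step is added, and half of the material is lost.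

Further compounds

F1 | step 10 | (2R,3S)-2-[(1R,5R)-2-{[(tert-butyldimethylsilyl)oxy]methyl}-6-oxo-5-(prop-1-en-2-yl)cyclohex-2-en-1-yl]-3,7-dimethyloct-6-enal | O=C[C@H]([C@@H](C)CCC=C(C)C)[C@@H]1C(CO[Si](C)(C)C(C)(C)C)=CC[C@H](C(C)=C)C1=O
F2 | step 10 | bicyclic chloro hydroxy ketone (C1–C2 bond made; seven-membered ring C1–C2–C3(Cl)(Me)–C4–C11(=O)–C8–C9; either epimer at the chlorine-bearing carbon) | O[C@@H]1CC(C)(Cl)[C@H]2CC=C(CO[Si](C)(C)C(C)(C)C)[C@H](C2=O)[C@H]1[C@@H](C)CCC=C(C)C
F3 | step 7 | (S)-3,7-dimethyloct-6-en-1-yne | C#C[C@@H](C)CCC=C(C)C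
F4 | step 7 | (S,E)-1-iodo-3,7-dimethylocta-1,6-diene | I/C=C/[C@@H](C)CCC=C(C)C
F5 | step 7 | (E)-enol ether of 7 with the (3S)-3,7-dimethylocta-1,6-dien-1-yl group | O(/C=C/[C@@H](C)CCC=C(C)C)[C@@H]1C[C@H](C(C)=C)C(OC)(OC)C=C1CO[Si](C)(C)C(C)(C)C
F6 | step 4 | racemic 2-{[(tert-butyldimethylsilyl)oxy]methyl}-4,4-dimethoxy-5-(prop-1-en-2-yl)cyclohex-2-en-1-one | O=C1CC(C(C)=C)C(OC)(OC)C=C1CO[Si](C)(C)C(C)(C)C
F7 | step 4 | racemic cis-2-{[(tert-butyldimethylsilyl)oxy]methyl}-4,4-dimethoxy-5-(prop-1-en-2-yl)cyclohex-2-en-1-ol | OC1CC(C(C)=C)C(OC)(OC)C=C1CO[Si](C)(C)C(C)(C)C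
F8 | step 4 | (1S,5S)-2-{[(tert-butyldimethylsilyl)oxy]methyl}-4,4-dimethoxy-5-(prop-1-en-2-yl)cyclohex-2-en-1-yl (3S)-3,7-dimethyloct-6-enoate | O=C(C[C@@H](C)CCC=C(C)C)O[C@H]1C[C@@H](C(C)=C)C(OC)(OC)C=C1CO[Si](C)(C)C(C)(C)C
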